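**Retrosynthetic overview**
1. No ring is formed: both benzene rings are bought, and the only skeletal bond made is the diaryl ether C–O bond (Ullmann coupling of a ring-A bromide with a ring-B phenol).
2. Target 10 ⇐ one Lewis-acid deprotection of 8 (two benzyl groups and the one methoxy group flanked by OAr and Cl).
3. 8 ⇐ 2-bromo-4-chloro-3,5-dimethoxybenzoic acid 4 + phenol 7.
4. 4 ⇐ bromination ⇐ chlorination between the two methoxy groups of 3,5-dimethoxybenzoic acid 1; the symmetry of 1 and 3 makes both halogenations regiochemically unambiguous.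
5. 7 ⇐ double benzylation of 2,6-dihydroxy-4-methylbenzoic acid 5.

Assumption: the target has no stereocentre (it is achiral), so the given SMILES is the full structure and no enantiocontrol is needed.

**Route**

Step 1
Reactants: 1 3,5-dimethoxybenzoic acid
Product: 3 4-chloro-3,5-dimethoxybenzoic acid, via 4-potassio dianion 2 (not isolated)
Conditions: n-BuLi/t-BuOK (4 equiv each), THF, −78 °C; C2Cl6, −78 °C → rt; aq. HCl
Reagents that add atoms: hexachloroethane ClC(Cl)(Cl)C(Cl)(Cl)Cl
Why: The Schlosser superbase removes the most acidic ring proton of the carboxylate (flanked by both OMe groups, para to CO2−) and the aryl-metal takes Cl+ from C2Cl6 (directed metalation–electrophilic chlorination).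

Step 2
Reactants: 3 4-chloro-3,5-dimethoxybenzoic acid
Product: 4 2-bromo-4-chloro-3,5-dimethoxybenzoic acid
Conditions: NBS (1.05 equiv), MeCN, 0 °C → rt
Reagents that add atoms: N-bromosuccinimide O=C1CCC(=O)N1Br
Why: Electrophilic aromatic bromination at one of the two equivalent CH positions (ortho/para to the OMe groups) stops at mono-bromination because the new Br twists the neighbouring OMe out of conjugation and deactivates the ring.

Step 3
Reactants: 5 2,6-dihydroxy-4-methylbenzoic acid
Product: 7 benzyl 2-(benzyloxy)-6-hydroxy-4-methylbenzoate, via benzyl 2,6-dihydroxy-4-methylbenzoate 6 (not isolated)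
Conditions: BnBr (2.1 equiv), K2CO3, DMF, rt
Reagents that add atoms: benzyl bromide BrCc1ccccc1
Why: Williamson-type alkylation benzylates the carboxylate and then one phenoxide, while the last OH is hydrogen-bonded to the ester carbonyl and reacts much more slowly.

Step 4
Reactants: 4 2-bromo-4-chloro-3,5-dimethoxybenzoic acid, 7 benzyl 2-(benzyloxy)-6-hydroxy-4-methylbenzoate (1.3 equiv)
Product: 8 2-[3-(benzyloxy)-2-(benzyloxycarbonyl)-5-methylphenoxy]-4-chloro-3,5-dimethoxybenzoic acid
Conditions: Cu2O (0.3 equiv), K2CO3 (3 equiv), pyridine, 115 °C, Ar; aq. HCl work-up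
Reagents that add atoms: none
Why: Ullmann (Hurtley-type) condensation in which the ortho-carboxylate directs copper to the C–Br bond, so the phenoxide of 7 displaces bromide and leaves the more hindered, unactivated C–Cl bond alone.

Step 5
Reactants: 8 2-[3-(benzyloxy)-2-(benzyloxycarbonyl)-5-methylphenoxy]-4-chloro-3,5-dimethoxybenzoic acid
Product: 10 2-(2-carboxy-3-hydroxy-5-methylphenoxy)-4-chloro-3-hydroxy-5-methoxybenzoic acid, via debenzylated dimethyl ether 9 (not isolated)
Conditions: BCl3 (8 equiv), C6HMe5 (6 equiv), CH2Cl2, −78 °C → rt; MeOH/H2O quench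
Reagents that add atoms: none
Why: Lewis-acid cleavage removes the benzyl ether and benzyl ester first (benzyl cation trapped by pentamethylbenzene), then on warming the one methoxy group flanked by two ortho substituents (OAr and Cl, twisted and able to chelate boron with the ether oxygen), while the in-plane 5-OMe survives.

**Compound list**
1 | 3,5-dimethoxybenzoic acid | COc1cc(cc(OC)c1)C(=O)O | starting material
2 | dipotassium 4-carboxylato-2,6-dimethoxybenzen-1-ide (4-potassio dianion of 1; mixed Li/K aggregate in the flask) | COc1cc(cc(OC)[c-]1)C(=O)[O-].[K+].[K+] | intermediate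
3 | 4-chloro-3,5-dimethoxybenzoic acid | COc1cc(cc(OC)c1Cl)C(=O)O | intermediate
4 | 2-bromo-4-chloro-3,5-dimethoxybenzoic acid | COc1cc(C(=O)O)c(Br)c(OC)c1Cl | intermediate
5 | 2,6-dihydroxy-4-methylbenzoic acid | Cc1cc(O)c(C(=O)O)c(O)c1 | starting material
6 | benzyl 2,6-dihydroxy-4-methylbenzoate | Cc1cc(O)c(C(=O)OCc2ccccc2)c(O)c1 | intermediate
7 | benzyl 2-(benzyloxy)-6-hydroxy-4-methylbenzoate | Cc1cc(O)c(C(=O)OCc2ccccc2)c(OCc3ccccc3)c1 | intermediate
8 | 2-[3-(benzyloxy)-2-(benzyloxycarbonyl)-5-methylphenoxy]-4-chloro-3,5-dimethoxybenzoic acid | COc1cc(C(=O)O)c(Oc2cc(C)cc(OCc3ccccc3)c2C(=O)OCc4ccccc4)c(OC)c1Cl | intermediate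
9 | 2-(2-carboxy-3-hydroxy-5-methylphenoxy)-4-chloro-3,5-dimethoxybenzoic acid (boron-bound in the flask, drawn free) | COc1cc(C(=O)O)c(Oc2cc(C)cc(O)c2C(=O)O)c(OC)c1Cl | intermediate
10 | 2-(2-carboxy-3-hydroxy-5-methylphenoxy)-4-chloro-3-hydroxy-5-methoxybenzoic acid (CNP0310398.0) | COc1cc(C(=O)O)c(Oc2cc(C)cc(O)c2C(=O)O)c(O)c1Cl | target

**Totals**
Total step count: 5. Longest linear sequence: 4 steps (1 → 2 → 4 → 5); the ring-B branch is step 3 → 4 → 5.

**Steps most likely to fail, with fallbacks**

Step 4 (Ullmann coupling) is the riskiest: the bromide is flanked on both sides and the phenol is hydrogen-bonded and electron-poor. The fallback reverses the polarity and makes the ether by SNAr. It sets out from 4. Copper-catalysed hydrolysis of the bromide (CuSO4 cat., aq. NaOH, 100 °C) gives 4-chloro-2-hydroxy-3,5-dimethoxybenzoic acid F4. Separately, purchased 2,6-difluoro-4-methylbenzaldehyde (Cc1cc(F)c(C=O)c(F)c1) is mono-substituted with benzyl alcohol (K2CO3, DMF, 70 °C) to 2-(benzyloxy)-6-fluoro-4-methylbenzaldehyde F5. The dipotassium salt of F4 displaces the aldehyde-activated fluoride of F5 (K2CO3, DMSO, 110 °C) to give 2-[3-(benzyloxy)-2-formyl-5-methylphenoxy]-4-chloro-3,5-dimethoxybenzoic acid F6. Pinnick oxidation (NaClO2, NaH2PO4, 2-methyl-2-butene, t-BuOH/H2O) gives 2-[3-(benzyloxy)-2-carboxy-5-methylphenoxy]-4-chloro-3,5-dimethoxybenzoic acid F7. Under the conditions of step 5, F7 is debenzylated to 9, where the fallback comes back to the route, and goes on to 10.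

Step 5 (selective demethylation) may fail to distinguish the two methoxy groups of ring A. The fallback differentiates them before the coupling, so that only benzyl groups are removed at the end. It sets out from 4. NaSEt (DMF, 100 °C) removes by SN2 the methyl of the methoxy group flanked by Br and Cl, which gives the better phenoxide leaving group, to give 2-bromo-4-chloro-3-hydroxy-5-methoxybenzoic acid F8. BnBr/K2CO3 (DMF) gives benzyl 3-(benzyloxy)-2-bromo-4-chloro-5-methoxybenzoate F9. Ligand-assisted Ullmann coupling with 7 (CuI, picolinic acid, K3PO4, DMSO, 90 °C) gives benzyl 3-(benzyloxy)-2-[3-(benzyloxy)-2-(benzyloxycarbonyl)-5-methylphenoxy]-4-chloro-5-methoxybenzoate F10. BCl3/C6HMe5 (CH2Cl2, −78 → 0 °C) then cleaves the four benzyl groups only, and the fallback comes back to the route at 10.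

Step 1 (superbase metalation) may give C2 metalation next to the carboxylate or attack on the carboxylate. The fallback takes the carboxyl group out of play during the metalation. It sets out from 1. LiAlH4 (THF) gives (3,5-dimethoxyphenyl)methanol F1. n-BuLi/TMEDA (2.3 equiv, THF/hexane, 0 °C → rt) lithiates between the two methoxy groups to lithium (4-lithio-3,5-dimethoxyphenyl)methanolate F2. A C2Cl6 quench gives (4-chloro-3,5-dimethoxyphenyl)methanol F3. KMnO4 (aq. acetone) oxidises F3 to the acid, and the fallback comes back to the route at 3.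

**Further compounds**
F1 | step 1 | (3,5-dimethoxyphenyl)methanol | COc1cc(CO)cc(OC)c1
F2 | step 1 | lithium (4-lithio-3,5-dimethoxyphenyl)methanolate | [Li]c1c(OC)cc(CO[Li])cc1OC
F3 | step 1 | (4-chloro-3,5-dimethoxyphenyl)methanol | COc1cc(CO)cc(OC)c1Cl
F4 | step 4 | 4-chloro-2-hydroxy-3,5-dimethoxybenzoic acid | COc1cc(C(=O)O)c(O)c(OC)c1Cl
F5 | step 4 | 2-(benzyloxy)-6-fluoro-4-methylbenzaldehyde | Cc1cc(F)c(C=O)c(OCc2ccccc2)c1
F6 | step 4 | 2-[3-(benzyloxy)-2-formyl-5-methylphenoxy]-4-chloro-3,5-dimethoxybenzoic acid | COc1cc(C(=O)O)c(Oc2cc(C)cc(OCc3ccccc3)c2C=O)c(OC)c1Cl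
F7 | step 4 | 2-[3-(benzyloxy)-2-carboxy-5-methylphenoxy]-4-chloro-3,5-dimethoxybenzoic acid | COc1cc(C(=O)O)c(Oc2cc(C)cc(OCc3ccccc3)c2C(=O)O)c(OC)c1Cl
F8 | step 5 | 2-bromo-4-chloro-3-hydroxy-5-methoxybenzoic acid | COc1cc(C(=O)O)c(Br)c(O)c1Cl
F9 | step 5 | benzyl 3-(benzyloxy)-2-bromo-4-chloro-5-methoxybenzoate | COc1cc(C(=O)OCc2ccccc2)c(Br)c(OCc3ccccc3)c1Cl
F10 | step 5 | benzyl 3-(benzyloxy)-2-[3-(benzyloxy)-2-(benzyloxycarbonyl)-5-methylphenoxy]-4-chloro-5-methoxybenzoate | COc1cc(C(=O)OCc2ccccc2)c(Oc3cc(C)cc(OCc4ccccc4)c3C(=O)OCc5ccccc5)c(OCc6ccccc6)c1Cl
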